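## The problem

The target 17 is a trans-2,3-disubstituted 1,4-benzodioxane. In the labels used throughout, C7 carries ring A (4-hydroxy-3,5-dimethoxyphenyl) and C8 carries the hydroxymethyl carbon C9. C7 is bonded through O3' to C3' and C8 through O4' to C4' of the benzo ring B, whose C1' bears an (E)-propenal, so O3' is meta and O4' para to the side chain. The first question is therefore regiochemical: the two oxygens of ring B are almost equivalent in a catechol and must be introduced one after the other. The only stereocentres are C7 and C8, adjacent, both S, trans. The trans isomer is the more stable one, so one centre set in absolute terms can steer the other whenever C8 is epimerisable or C7 is formed reversibly. Three groups restrict the reagents. The enal is sensitive to hydride, hydrogen and amines. The ring A phenol lies para to the benzylic C7–O3' bond and can open the dioxane through a quinone methide under base or oxidant. That benzylic ether can also ionise under strong acid. The feature that invites a conjugate-addition closure is that C7 is beta to C9. With C9 as an aldehyde and C7=C8 unsaturated, C7 is a Michael terminus six atoms from the O3' phenol and the precursor is flat and achiral. At the acid oxidation level the same C9 can be tied to O3' as a six-membered lactone.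

## Retrosynthesis

17 from 16. The O–benzyl bond of ring A is cut last. The ring A phenol is kept masked until the end because its phenoxide could open the dioxane at C7. Benzyl is chosen because aldehyde 7 is commercial with it in place and the ether is inert to peracid, amide base, hydride and amine catalysis. Hydrogenolysis is excluded by the enal, so the forward step must be a low-temperature Lewis-acid cleavage that spares the enal and the C7–O3' bond.

16 from 13 and 14. The C1'–vinyl bond is cut (Heck disconnection). The alternative, an aldehyde on ring B, would compete with 7 in the condensation and with C9 in the amine-catalysed step. A bromide is silent in all of these. Acetal 14 delivers the three carbons at the aldehyde oxidation level in one operation. The forward reaction must tolerate the free C9 hydroxyl and leave C7 and C8 alone; neither is acidic in 13.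

13 from 12. C9 is returned to the aldehyde. Aldehyde 12 is configurationally fragile because C8–H is acidic and the ring can reopen by the reverse conjugate addition. The forward reduction must therefore be faster than both, so it is done at once and cold.

12 from 11 (key disconnection). The C7–O3' bond and the C8–H bond are cut, giving the achiral hydroxy enal 11. Against a displacement at C8 or an aryl–oxygen coupling, this cut needs no stereocentre in the precursor and lets a catalyst set C7 while C8 follows by equilibration. The forward step must make a doubly donor-substituted enal electrophilic, favour one face, and be stopped before the reverse reaction erodes the result.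

11 from 10. Compound 11 cannot be assembled under hydroxide or amine conditions, since these would cyclise it without control. The O3' hydroxyl and the C9 carbonyl are therefore hidden together as the aryl lactone 10 (C9–O3' acyl bond). One hydride equivalent at low temperature must stop at the lactol stage and release both groups without base.

10 from 6 and 7. The C7=C8 bond is cut as an aldol condensation. The lactone carbonyl acidifies C8, 7 cannot enolise, and ring A arrives convergently. An α-aryloxyacetaldehyde route would need a separate phenol protecting group and a mixed aldol between two aldehydes. The forward step must control the reactive aryl-ester enolate and give the Z alkene.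

6 from 5, 5 from 3, 3 from 1 and 2. The lactone C–O bond is cut (lactonisation of 5). The C3'–O3' bond is traced to the formyl carbon of 3 (Baeyer–Villiger). The O4'–C8 bond is a Williamson ether from 1 and 2. This sequence solves the regiochemistry: the only hydroxyl of 1 is para to bromine and becomes O4', and the formyl carbon, meta to bromine, becomes O3'. All four materials 1, 2, 7 and 14 are commercial.

## Roads not taken

Alternative 1: Quinone methide closure. The cut is again C7–O3', but at the phenol oxidation level. Ag2O would oxidise the free ring A phenol of 4-{[(2R)-1-hydroxy-3-(4-hydroxy-3,5-dimethoxyphenyl)propan-2-yl]oxy}-3-hydroxybenzaldehyde A1 to its para-quinone methide, and O3'–H would add to C7 in a 6-exo-trig closure. The product would be (2S,3S)-3-(4-hydroxy-3,5-dimethoxyphenyl)-2-(hydroxymethyl)-2,3-dihydro-1,4-benzodioxine-6-carbaldehyde A2.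

- Merits: the closure follows the biogenetic pattern and belongs to a known reaction class. Ring A needs no protecting group. C9 is already an alcohol, and A2 is one Wittig two-carbon extension from 17.
- Weak points: A1 must already carry C8 in enantioenriched form, which means a secondary alkyl aryl ether made by displacement on a chiral diol derivative, with its own steps and protecting groups. The quinone methide has a hydrogen at C8 and can tautomerise to the enol ether, which destroys that centre. The trans selectivity rests on substrate control only. A silver oxidant must tolerate a second electron-rich phenol and an aldehyde.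
- Comparison: this road is better in the certainty of its ring closure and in the length of its endgame. The chosen plan sets against it that both stereocentres come from one catalytic step on an achiral compound, and that ring A stays masked so no quinone methide can form before the last step.

Alternative 2: Epoxy ether isomerisation. The cut is C8–O4'. K2CO3 in methanol would free the O4' phenoxide of 2-{(S)-[4-(benzyloxy)-3,5-dimethoxyphenyl][(2R)-oxiran-2-yl]methoxy}-4-(1,3-dioxolan-2-yl)phenyl acetate A3. The phenoxide would open the epoxide at C8 with inversion (6-exo-tet) to give [(2S,3S)-3-[4-(benzyloxy)-3,5-dimethoxyphenyl]-6-(1,3-dioxolan-2-yl)-2,3-dihydro-1,4-benzodioxin-2-yl]methanol A4.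

- Merits: the closure is stereospecific. Both centres can be traced to an epoxy alcohol from a Sharpless epoxidation, so the absolute configuration is more predictable than in the chosen plan.
- Weak points: the C7–O3' ether of A3 has to be made by opening an epoxy alcohol at the benzylic carbon with a hindered phenol, where the electron-rich ring A invites ionisation and loss of configuration. The diol must then be converted to the terminal epoxide. Attack at the primary C9 (7-endo) competes with the wanted attack at the secondary C8. Three protecting groups (acetate, dioxolane, benzyl) are moved.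
- Comparison: this road is better in stereochemical predictability. The chosen plan sets against it a shorter sequence with one protecting group and no stoichiometric chiral reagent.

Alternative 3: Copper-catalysed aryl ether closure. The cut is C3'–O3'. CuI with a phenanthroline ligand and Cs2CO3 would couple the C7 hydroxyl of 3-bromo-4-{[(1S,2S)-1-[4-(benzyloxy)-3,5-dimethoxyphenyl]-1-hydroxy-3-{[tri(propan-2-yl)silyl]oxy}propan-2-yl]oxy}benzaldehyde A5 with the ring B bromide. The product would be (2S,3S)-3-[4-(benzyloxy)-3,5-dimethoxyphenyl]-2-{[tri(propan-2-yl)silyloxy]methyl}-2,3-dihydro-1,4-benzodioxine-6-carbaldehyde A6.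

- Merits: neither stereocentre is touched in the closure. The bromine marks C3' directly, which solves the ring B regiochemistry more simply than the Baeyer–Villiger sequence of the chosen plan.
- Weak points: both stereocentres must first be built in the open chain with the correct relative configuration. That requires an auxiliary-controlled glycolate aldol or a dihydroxylation followed by a selective displacement. A hot carbonate base acts on a secondary benzylic alkoxide beside an aryl aldehyde, and a silyl group can migrate from O9 to O7 and send the wrong oxygen into the coupling.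
- Comparison: this road is better in the security of the stereocentres during ring closure and in the regiochemical device. The chosen plan sets against it the catalytic origin of chirality and a shorter linear sequence.

Key step: step 6

Assumption: 11 is written as the open hydroxy enal; it is expected to equilibrate with its six-membered lactol (O3' added to C9), and both tautomers reach the same iminium ion.

Assumption: the amine derived from quinine is taken to give the 7S product; if the sense proves opposite, the pseudo-enantiomeric amine derived from quinidine takes its place.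

## Route

Step 1
Reactants: 1 5-bromosalicylaldehyde (5-bromo-2-hydroxybenzaldehyde); 2 ethyl bromoacetate
Product: 3 ethyl (4-bromo-2-formylphenoxy)acetate
Conditions: K2CO3, acetone, reflux
Reagents that add atoms: none
Why: Williamson ether synthesis; the only hydroxyl of 1 is para to bromine, so O4' and C8 are placed without ambiguity, and carbonate in acetone is mild enough to avoid the intramolecular aldol that leads to a benzofuran.

Step 2
Reactants: 3 ethyl (4-bromo-2-formylphenoxy)acetate
Product: 5 (4-bromo-2-hydroxyphenoxy)acetic acid, via aryl formate 4 (not isolated)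
Conditions: mCPBA, CH2Cl2, 0 °C to rt; aq. NaHCO3 wash; then NaOH, MeOH–H2O, 0 °C to rt; then HCl
Reagents that add atoms: meta-chloroperoxybenzoic acid, OOC(=O)c1cccc(Cl)c1; sodium hydroxide, [Na+].[OH-]
Why: Baeyer–Villiger (Dakin-type) oxidation of an ortho-alkoxybenzaldehyde, in which the electron-rich aryl group migrates to give formate 4; saponification then cleaves the formate and the ethyl ester together, and the new O3' hydroxyl is necessarily meta to bromine.

Step 3
Reactants: 5 (4-bromo-2-hydroxyphenoxy)acetic acid
Product: 6 7-bromo-1,4-benzodioxin-2(3H)-one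
Conditions: TsOH·H2O (cat.), toluene, reflux, Dean–Stark
Reagents that add atoms: none
Why: acid-catalysed intramolecular esterification to a six-membered aryl lactone, driven by azeotropic removal of water; the lactone masks O3' and C9 together and acidifies C8.

Step 4
Reactants: 6 7-bromo-1,4-benzodioxin-2(3H)-one; 7 4-(benzyloxy)-3,5-dimethoxybenzaldehyde
Product: 10 (3Z)-3-{[4-(benzyloxy)-3,5-dimethoxyphenyl]methylidene}-7-bromo-1,4-benzodioxin-2(3H)-one, via aldol adduct 8 (not isolated), via mesylate 9 (not isolated)
Conditions: LiN(SiMe3)2, THF, −78 °C (6 added to the base); 7; then MsCl, −78 to −20 °C; then DBU, −20 °C to rt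
Reagents that add atoms: none
Why: aldol condensation carried out as directed aldol addition of the lactone lithium enolate to the non-enolisable aldehyde 7, mesylation of the aldolate and E1cB elimination; the reversible elimination should favour the Z isomer, in which the aryl group lies on the side of O4' and away from the lactone carbonyl, as in aurone-type arylidene heterocycles.

Step 5
Reactants: 10 (3Z)-3-{[4-(benzyloxy)-3,5-dimethoxyphenyl]methylidene}-7-bromo-1,4-benzodioxin-2(3H)-one
Product: 11 (2Z)-3-[4-(benzyloxy)-3,5-dimethoxyphenyl]-2-(4-bromo-2-hydroxyphenoxy)prop-2-enal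
Conditions: iBu2AlH (1.1 equiv), CH2Cl2, −78 °C; MeOH, −78 °C; aq. potassium sodium tartrate
Reagents that add atoms: none
Why: partial reduction of an aryl lactone to the lactol oxidation level, as with dihydrocoumarins; the tetrahedral aluminate should persist until the cold quench, and its collapse frees the enal and the O3' phenol together without any base, while bromide, benzyl ether and enol ether are inert.

Step 6
Reactants: 11 (2Z)-3-[4-(benzyloxy)-3,5-dimethoxyphenyl]-2-(4-bromo-2-hydroxyphenoxy)prop-2-enal
Product: 12 (2R,3S)-3-[4-(benzyloxy)-3,5-dimethoxyphenyl]-6-bromo-2,3-dihydro-1,4-benzodioxine-2-carbaldehyde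
Conditions: 9-amino-9-deoxy-epi-quinine (20 mol%), CF3CO2H (40 mol%), toluene, 0 °C; cold aq. citric acid wash
Reagents that add atoms: none
Why: Proposed new method: the primary amine condenses with C9 of 11 (or opens its lactol) to an iminium ion whose lowered LUMO should make C7 electrophilic although O4' on C8 pushes electron density towards it; the O3' phenol, held by hydrogen bonding to the quinuclidine nitrogen or its trifluoroacetate, adds to C7, the enamine is protonated at C8, and hydrolysis releases 12 and the catalyst. The closest known reaction types are the organocatalytic intramolecular oxa-Michael addition of phenols to enones and enals (flavanone and chroman synthesis) and cinchona primary-amine iminium catalysis of alpha-branched enals; an alpha-aryloxy-beta-aryl enal has been used in neither. The dioxane ring closes in 6-endo-trig mode with C7=C8 inside the new ring, the geometry of the 2'-hydroxychalcone to flavanone closure. C7 is set by the catalyst, which shields one face of the iminium ion while delivering the phenol to the other, and the amine from quinine is taken to give 7S. C8 is set by thermodynamics: it is alpha to the aldehyde and bears an aryloxy group, so it equilibrates through enamine and enol to the trans isomer with both substituents pseudo-equatorial. The step needs the catalysed path to outrun the uncatalysed addition and the reverse reaction; the neutral phenol and weak acceptor character of free 11 at 0 °C should secure the first, and immediate reduction in step 7 the second. Ring A is a weaker donor than it looks, because its 4-oxygen is twisted out of conjugation by the two flanking methoxy groups, which are themselves meta to C7. A primary amine is chosen because the alpha substituent hinders iminium formation with secondary amines.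

Step 7
Reactants: 12 (2R,3S)-3-[4-(benzyloxy)-3,5-dimethoxyphenyl]-6-bromo-2,3-dihydro-1,4-benzodioxine-2-carbaldehyde
Product: 13 [(2S,3S)-3-[4-(benzyloxy)-3,5-dimethoxyphenyl]-6-bromo-2,3-dihydro-1,4-benzodioxin-2-yl]methanol
Conditions: NaBH4, EtOH–CH2Cl2, −20 °C (crude 12, used at once)
Reagents that add atoms: none
Why: borohydride 1,2-reduction of the aldehyde; it removes the acidic C8–H and the path for ring opening, so both stereocentres are fixed (the descriptor at C8 changes from R to S only because the priorities change).

Step 8
Reactants: 13 [(2S,3S)-3-[4-(benzyloxy)-3,5-dimethoxyphenyl]-6-bromo-2,3-dihydro-1,4-benzodioxin-2-yl]methanol; 14 acrolein diethyl acetal (3,3-diethoxyprop-1-ene)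
Product: 16 (2E)-3-[(2S,3S)-3-[4-(benzyloxy)-3,5-dimethoxyphenyl]-2-(hydroxymethyl)-2,3-dihydro-1,4-benzodioxin-6-yl]prop-2-enal, via diethyl acetal 15 (not isolated)
Conditions: Pd(OAc)2 (cat.), nBu4NOAc, K2CO3, KCl, DMF, 90 °C; then 2 M HCl, rt
Reagents that add atoms: water, O
Why: Mizoroki–Heck reaction of the aryl bromide with the allylic acetal under acetate/carbonate/chloride conditions, which direct beta-hydride elimination towards the arene and give the E-cinnamyl acetal; aqueous acid then hydrolyses the acetal, and the free C9 hydroxyl and the non-acidic stereocentres are spectators.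

Step 9
Reactants: 16 (2E)-3-[(2S,3S)-3-[4-(benzyloxy)-3,5-dimethoxyphenyl]-2-(hydroxymethyl)-2,3-dihydro-1,4-benzodioxin-6-yl]prop-2-enal
Product: 17 (2E)-3-[(2S,3S)-3-(4-hydroxy-3,5-dimethoxyphenyl)-2-(hydroxymethyl)-2,3-dihydro-1,4-benzodioxin-6-yl]prop-2-enal
Conditions: BCl3, C6HMe5, CH2Cl2, −78 °C; then aq. NaHCO3
Reagents that add atoms: none
Why: Lewis-acid cleavage of an aryl benzyl ether with pentamethylbenzene as a non-basic cation scavenger (Friedel–Crafts capture of the benzyl cation); the crowded oxygen between two methoxy groups is the most readily cleaved ether, so the methyl ethers, the enal and the C7–O3' bond should survive at −78 °C.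

## Compound list

1 | 5-bromosalicylaldehyde (5-bromo-2-hydroxybenzaldehyde) | O=Cc1cc(Br)ccc1O | starting material
2 | ethyl bromoacetate | CCOC(=O)CBr | starting material
3 | ethyl (4-bromo-2-formylphenoxy)acetate | CCOC(=O)COc1ccc(Br)cc1C=O | intermediate
4 | ethyl [4-bromo-2-(formyloxy)phenoxy]acetate (not isolated) | CCOC(=O)COc1ccc(Br)cc1OC=O | intermediate
5 | (4-bromo-2-hydroxyphenoxy)acetic acid | OC(=O)COc1ccc(Br)cc1O | intermediate
6 | 7-bromo-1,4-benzodioxin-2(3H)-one | O=C1COc2ccc(Br)cc2O1 | intermediate
7 | 4-(benzyloxy)-3,5-dimethoxybenzaldehyde | COc1cc(C=O)cc(OC)c1OCc1ccccc1 | starting material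
8 | 3-{[4-(benzyloxy)-3,5-dimethoxyphenyl](hydroxy)methyl}-7-bromo-1,4-benzodioxin-2(3H)-one (lithium alkoxide in the flask, mixture of diastereomers, not isolated) | O=C1Oc2cc(Br)ccc2OC1C(O)c1cc(OC)c(OCc2ccccc2)c(OC)c1 | intermediate
9 | [4-(benzyloxy)-3,5-dimethoxyphenyl](7-bromo-2-oxo-2,3-dihydro-1,4-benzodioxin-3-yl)methyl methanesulfonate (mixture of diastereomers, not isolated) | O=C1Oc2cc(Br)ccc2OC1C(OS(C)(=O)=O)c1cc(OC)c(OCc2ccccc2)c(OC)c1 | intermediate
10 | (3Z)-3-{[4-(benzyloxy)-3,5-dimethoxyphenyl]methylidene}-7-bromo-1,4-benzodioxin-2(3H)-one | O=C1Oc2cc(Br)ccc2O/C1=C\c1cc(OC)c(OCc2ccccc2)c(OC)c1 | intermediate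
11 | (2Z)-3-[4-(benzyloxy)-3,5-dimethoxyphenyl]-2-(4-bromo-2-hydroxyphenoxy)prop-2-enal | O=C/C(Oc1ccc(Br)cc1O)=C/c1cc(OC)c(OCc2ccccc2)c(OC)c1 | intermediate
12 | (2R,3S)-3-[4-(benzyloxy)-3,5-dimethoxyphenyl]-6-bromo-2,3-dihydro-1,4-benzodioxine-2-carbaldehyde (trans) | COc1cc(cc(OC)c1OCc1ccccc1)[C@@H]1Oc2cc(Br)ccc2O[C@H]1C=O | intermediate
13 | [(2S,3S)-3-[4-(benzyloxy)-3,5-dimethoxyphenyl]-6-bromo-2,3-dihydro-1,4-benzodioxin-2-yl]methanol | COc1cc(cc(OC)c1OCc1ccccc1)[C@@H]1Oc2cc(Br)ccc2O[C@H]1CO | intermediate
14 | acrolein diethyl acetal (3,3-diethoxyprop-1-ene) | C=CC(OCC)OCC | starting material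
15 | [(2S,3S)-3-[4-(benzyloxy)-3,5-dimethoxyphenyl]-6-[(1E)-3,3-diethoxyprop-1-en-1-yl]-2,3-dihydro-1,4-benzodioxin-2-yl]methanol (not isolated) | COc1cc(cc(OC)c1OCc1ccccc1)[C@@H]1Oc2cc(/C=C/C(OCC)OCC)ccc2O[C@H]1CO | intermediate
16 | (2E)-3-[(2S,3S)-3-[4-(benzyloxy)-3,5-dimethoxyphenyl]-2-(hydroxymethyl)-2,3-dihydro-1,4-benzodioxin-6-yl]prop-2-enal | COc1cc(cc(OC)c1OCc1ccccc1)[C@@H]1Oc2cc(/C=C/C=O)ccc2O[C@H]1CO | intermediate
17 | (2E)-3-[(2S,3S)-3-(4-hydroxy-3,5-dimethoxyphenyl)-2-(hydroxymethyl)-2,3-dihydro-1,4-benzodioxin-6-yl]prop-2-enal | COc1cc([C@@H]2Oc3cc(/C=C/C=O)ccc3O[C@H]2CO)cc(OC)c1O | target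

## Step count and risks

Total: 9 steps. Longest linear sequence: 9 steps (1 to 17); 7 enters at step 4 and 14 at step 8.

Least certain steps:

Step 6 (key step). The iminium ion of a doubly donor-substituted, alpha-branched enal may form too slowly or be too weak an acceptor for turnover. The material may also rest as the lactol or as an N,O-acetal, facial discrimination may be poor, and the reverse reaction may erode the enantiomeric purity before the reduction. The fallback closes the ring by known chemistry at the alcohol level. It sets out from 6 and 7: the aldol addition of step 4 is quenched cold with acetic acid so that 8 is isolated. LiBH4 in THF opens the lactone reductively to 1-[4-(benzyloxy)-3,5-dimethoxyphenyl]-2-(4-bromo-2-hydroxyphenoxy)propane-1,3-diol F1. TsOH in toluene ionises the benzylic C7 hydroxyl and O3' captures the cation, giving racemic trans-[3-[4-(benzyloxy)-3,5-dimethoxyphenyl]-6-bromo-2,3-dihydro-1,4-benzodioxin-2-yl]methanol F2 (trans by equilibration through the cation). Preparative chromatography on a chiral stationary phase separates the enantiomers, and the route is rejoined at 13.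

Step 4. The aryl-lactone enolate may acylate a second molecule of lactone or open to a ketene. The lithium aldolate may collapse onto the aryl ester (beta-lactone formation and loss of CO2) before it is mesylated, and the elimination may give a mixture of alkene isomers. The fallback replaces the aldol by an olefination and sets out from 6. Radical bromination with N-bromosuccinimide and AIBN gives 3,7-dibromo-1,4-benzodioxin-2(3H)-one F3. A Michaelis–Arbuzov reaction with P(OEt)3 gives diethyl (7-bromo-2-oxo-2,3-dihydro-1,4-benzodioxin-3-yl)phosphonate F4. Horner–Wadsworth–Emmons olefination of 7 (LiCl, DBU, MeCN) returns to the route at 10.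

Step 5. The aluminate may collapse before the quench. That leads either to over-reduction to the allylic alcohol or to uncontrolled cyclisation of the aluminium phenoxide onto the Lewis-acid-activated enal. The fallback accepts the over-reduction. It sets out from 10: excess iBu2AlH gives (2Z)-3-[4-(benzyloxy)-3,5-dimethoxyphenyl]-2-(4-bromo-2-hydroxyphenoxy)prop-2-en-1-ol F5, and MnO2 in CH2Cl2 oxidises the allylic alcohol under neutral conditions, returning to the route at 11.

Step 8. Oxidative addition into the electron-rich bromide may be slow and the catalyst may precipitate as palladium black. Beta-hydride elimination towards the acetal carbon would give the saturated ester instead of the enal. The fallback builds the enal by redox adjustment and sets out from 13. A Heck reaction with methyl acrylate (Pd(OAc)2, P(o-tol)3, Et3N, DMF) gives methyl (2E)-3-[(2S,3S)-3-[4-(benzyloxy)-3,5-dimethoxyphenyl]-2-(hydroxymethyl)-2,3-dihydro-1,4-benzodioxin-6-yl]prop-2-enoate F6. iBu2AlH reduces the ester to (2E)-3-[(2S,3S)-3-[4-(benzyloxy)-3,5-dimethoxyphenyl]-2-(hydroxymethyl)-2,3-dihydro-1,4-benzodioxin-6-yl]prop-2-en-1-ol F7. MnO2 oxidises only the allylic alcohol and returns to the route at 16.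

Step 9. BCl3 may ionise the benzylic C7–O3' bond, which would cause epimerisation to the cis isomer or ring opening, or chloride may add to the enal. The fallback removes the benzyl group before the enal exists and sets out from 13. BCl3 and pentamethylbenzene at −78 °C give 4-[(2S,3S)-7-bromo-3-(hydroxymethyl)-2,3-dihydro-1,4-benzodioxin-2-yl]-2,6-dimethoxyphenol F8. The Heck reaction of step 8 with 14 then passes through 4-[(2S,3S)-7-[(1E)-3,3-diethoxyprop-1-en-1-yl]-3-(hydroxymethyl)-2,3-dihydro-1,4-benzodioxin-2-yl]-2,6-dimethoxyphenol F9, which is hydrolysed in the acid work-up, and the route is rejoined at 17.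

## Further compounds

F1 | step 6 | 1-[4-(benzyloxy)-3,5-dimethoxyphenyl]-2-(4-bromo-2-hydroxyphenoxy)propane-1,3-diol (mixture of stereoisomers) | OCC(Oc1ccc(Br)cc1O)C(O)c1cc(OC)c(OCc2ccccc2)c(OC)c1
F2 | step 6 | racemic trans-[3-[4-(benzyloxy)-3,5-dimethoxyphenyl]-6-bromo-2,3-dihydro-1,4-benzodioxin-2-yl]methanol | COc1cc(cc(OC)c1OCc1ccccc1)[C@@H]1Oc2cc(Br)ccc2O[C@H]1CO.COc1cc(cc(OC)c1OCc1ccccc1)[C@H]1Oc2cc(Br)ccc2O[C@@H]1CO
F3 | step 4 | 3,7-dibromo-1,4-benzodioxin-2(3H)-one (racemic) | O=C1Oc2cc(Br)ccc2OC1Br
F4 | step 4 | diethyl (7-bromo-2-oxo-2,3-dihydro-1,4-benzodioxin-3-yl)phosphonate (racemic) | CCOP(=O)(OCC)C1Oc2ccc(Br)cc2OC1=O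
F5 | step 5 | (2Z)-3-[4-(benzyloxy)-3,5-dimethoxyphenyl]-2-(4-bromo-2-hydroxyphenoxy)prop-2-en-1-ol | OC/C(Oc1ccc(Br)cc1O)=C/c1cc(OC)c(OCc2ccccc2)c(OC)c1
F6 | step 8 | methyl (2E)-3-[(2S,3S)-3-[4-(benzyloxy)-3,5-dimethoxyphenyl]-2-(hydroxymethyl)-2,3-dihydro-1,4-benzodioxin-6-yl]prop-2-enoate | COc1cc(cc(OC)c1OCc1ccccc1)[C@@H]1Oc2cc(/C=C/C(=O)OC)ccc2O[C@H]1CO
F7 | step 8 | (2E)-3-[(2S,3S)-3-[4-(benzyloxy)-3,5-dimethoxyphenyl]-2-(hydroxymethyl)-2,3-dihydro-1,4-benzodioxin-6-yl]prop-2-en-1-ol | COc1cc(cc(OC)c1OCc1ccccc1)[C@@H]1Oc2cc(/C=C/CO)ccc2O[C@H]1CO
F8 | step 9 | 4-[(2S,3S)-7-bromo-3-(hydroxymethyl)-2,3-dihydro-1,4-benzodioxin-2-yl]-2,6-dimethoxyphenol | COc1cc(cc(OC)c1O)[C@@H]1Oc2cc(Br)ccc2O[C@H]1CO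
F9 | step 9 | 4-[(2S,3S)-7-[(1E)-3,3-diethoxyprop-1-en-1-yl]-3-(hydroxymethyl)-2,3-dihydro-1,4-benzodioxin-2-yl]-2,6-dimethoxyphenol | COc1cc(cc(OC)c1O)[C@@H]1Oc2cc(/C=C/C(OCC)OCC)ccc2O[C@H]1CO
A1 | alternative 1 | 4-{[(2R)-1-hydroxy-3-(4-hydroxy-3,5-dimethoxyphenyl)propan-2-yl]oxy}-3-hydroxybenzaldehyde | O=Cc1ccc(O[C@H](Cc2cc(OC)c(O)c(OC)c2)CO)c(O)c1
A2 | alternative 1 | (2S,3S)-3-(4-hydroxy-3,5-dimethoxyphenyl)-2-(hydroxymethyl)-2,3-dihydro-1,4-benzodioxine-6-carbaldehyde | COc1cc(cc(OC)c1O)[C@@H]1Oc2cc(C=O)ccc2O[C@H]1CO
A3 | alternative 2 | 2-{(S)-[4-(benzyloxy)-3,5-dimethoxyphenyl][(2R)-oxiran-2-yl]methoxy}-4-(1,3-dioxolan-2-yl)phenyl acetate | COc1cc(cc(OC)c1OCc1ccccc1)[C@H](Oc1cc(C2OCCO2)ccc1OC(C)=O)[C@H]1CO1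
A4 | alternative 2 | [(2S,3S)-3-[4-(benzyloxy)-3,5-dimethoxyphenyl]-6-(1,3-dioxolan-2-yl)-2,3-dihydro-1,4-benzodioxin-2-yl]methanol | COc1cc(cc(OC)c1OCc1ccccc1)[C@@H]1Oc2cc(C3OCCO3)ccc2O[C@H]1CO
A5 | alternative 3 | 3-bromo-4-{[(1S,2S)-1-[4-(benzyloxy)-3,5-dimethoxyphenyl]-1-hydroxy-3-{[tri(propan-2-yl)silyl]oxy}propan-2-yl]oxy}benzaldehyde | COc1cc(cc(OC)c1OCc1ccccc1)[C@H](O)[C@H](CO[Si](C(C)C)(C(C)C)C(C)C)Oc1ccc(C=O)cc1Br
A6 | alternative 3 | (2S,3S)-3-[4-(benzyloxy)-3,5-dimethoxyphenyl]-2-{[tri(propan-2-yl)silyloxy]methyl}-2,3-dihydro-1,4-benzodioxine-6-carbaldehyde | COc1cc(cc(OC)c1OCc1ccccc1)[C@@H]1Oc2cc(C=O)ccc2O[C@H]1CO[Si](C(C)C)(C(C)C)C(C)C
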